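**Retrosynthetic overview**
- Target ⇐ cis-fused tetracycle in which ring C is closed and the ring B oxygen is tied to C3 as a lactone (ring D); aqueous acid opens ring D, expels CO2 and removes the MOM groups.
- Tetracycle ⇐ ring A 4-hydroxycoumarin + ring B salicylaldehyde in one flask: Knoevenagel condensation, translactonisation (closes ring D), enantioselective oxa-Michael addition (closes ring C, sets C2).
- Ring A piece ⇐ 2,4,6-trihydroxyacetophenone: C-prenylation, selective bis-MOM protection, carbonate annulation (fixes the 8-prenyl pattern).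
- Ring B piece ⇐ 4-bromophenol: γ-selective prenyl coupling (gives the 1,1-dimethylallyl group), then ortho-formylation.
- Ring order: rings A and B are bought; a temporary pyranone is put on ring A (step 3); rings D and C close together (step 6, the temporary pyranone opens in the same flask); ring D is opened (step 7).

The route is written for the thiourea pseudo-enantiomer, quinine- or quinidine-derived, that gives the 12aS tetracycle; the first run shows which this is.

**Step 1**
Reactants: 1 2,4,6-trihydroxyacetophenone; 2 prenyl bromide (1-bromo-3-methylbut-2-ene)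
Product: 3 1-[2,4,6-trihydroxy-3-(3-methylbut-2-en-1-yl)phenyl]ethan-1-one
Conditions: 1 (1.2 equiv), DBU (1.0 equiv), THF, 0 °C to 23 °C
Reagents that add atoms: none
Why: Friedel–Crafts-type C-allylation of the phloroglucinol phenoxide, in which the soft allylic bromide attacks a ring carbon flanked by two oxygens; the two free ring positions are equivalent and a slight excess of 1 limits bis-prenylation.

**Step 2**
Reactants: 3 1-[2,4,6-trihydroxy-3-(3-methylbut-2-en-1-yl)phenyl]ethan-1-one
Product: 4 1-[2-hydroxy-4,6-bis(methoxymethoxy)-3-(3-methylbut-2-en-1-yl)phenyl]ethan-1-one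
Conditions: MOMCl (2.1 equiv), i-Pr2NEt (2.5 equiv), CH2Cl2, 0 °C
Reagents that add atoms: chloromethyl methyl ether, COCCl
Why: MOM ether formation (O-alkylation) at the non-chelated 4-OH and the unhindered 6-OH, while the 2-OH, hydrogen-bonded to the ketone and flanked by the prenyl group, stays free and so becomes the ring C oxygen next to the prenyl group.

**Step 3**
Reactants: 4 1-[2-hydroxy-4,6-bis(methoxymethoxy)-3-(3-methylbut-2-en-1-yl)phenyl]ethan-1-one
Product: 5 4-hydroxy-5,7-bis(methoxymethoxy)-8-(3-methylbut-2-en-1-yl)-2H-chromen-2-one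
Conditions: NaH (4 equiv), (EtO)2CO (5 equiv), PhMe, 100 °C; then cold 1 M HCl to pH 4
Reagents that add atoms: diethyl carbonate, CCOC(=O)OCC
Why: Claisen-type ethoxycarbonylation of the methyl ketone enolate followed by lactonisation onto the only free phenol (classical 4-hydroxycoumarin synthesis), which gives a Knoevenagel-active vinylogous acid and stores the prenyl-flanked oxygen in a lactone that step 6 releases.

**Step 4**
Reactants: 6 4-bromophenol; 7 4,4,5,5-tetramethyl-2-(3-methylbut-2-en-1-yl)-1,3,2-dioxaborolane (prenylboronic acid pinacol ester)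
Product: 8 4-(2-methylbut-3-en-2-yl)phenol
Conditions: 7 (1.5 equiv), Pd(OAc)2 (2 mol %), bulky biaryl dialkylphosphine selected for γ-attack (4 mol %), aq K3PO4 (3 equiv), MeCN, 70 °C
Reagents that add atoms: none
Why: Ligand-controlled γ-selective Suzuki–Miyaura coupling of a 3,3-disubstituted allylboronate, in which SE2′ transmetalation places palladium on the tertiary carbon and fast reductive elimination gives the branched 1,1-dimethylallyl arene instead of the linear prenyl isomer.

**Step 5**
Reactants: 8 4-(2-methylbut-3-en-2-yl)phenol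
Product: 9 2-hydroxy-5-(2-methylbut-3-en-2-yl)benzaldehyde
Conditions: MgCl2 (1.5 equiv), Et3N (3.75 equiv), (CH2O)n (6.75 equiv), MeCN, reflux; 1 M HCl work-up
Reagents that add atoms: paraformaldehyde (formaldehyde source), C=O
Why: Casnati–Skattebøl ortho-formylation, in which the magnesium phenoxide delivers formaldehyde only to the ortho position (para is blocked) and a second formaldehyde oxidises the benzylic alkoxide to the aldehyde, leaving the isolated alkene untouched.

**Step 6**
Reactants: 5 4-hydroxy-5,7-bis(methoxymethoxy)-8-(3-methylbut-2-en-1-yl)-2H-chromen-2-one; 9 2-hydroxy-5-(2-methylbut-3-en-2-yl)benzaldehyde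
Product: 12 (6aS,12aS)-8,10-bis(methoxymethoxy)-2-(2-methylbut-3-en-2-yl)-11-(3-methylbut-2-en-1-yl)-6a,12a-dihydro-6H,7H-chromeno[4,3-b]chromene-6,7-dione, via Knoevenagel adduct 10 (not isolated), via aroylcoumarin 11 (not isolated)
Conditions: 9 (1.1 equiv), 9-amino-9-deoxy-epi-quinine- or 9-amino-9-deoxy-epi-quinidine-derived N-[3,5-bis(trifluoromethyl)phenyl]thiourea (10 mol %, whichever delivers the 12aS product), 4 Å molecular sieves, PhMe, 23 °C until 5 is consumed, then −25 °C, 48 h
Reagents that add atoms: none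
Why: Proposed new method: the ammonium salt formed from the acidic coumarin 5 and the catalyst's quinuclidine condenses with 9 (Knoevenagel) to give 10, whose ortho-phenol attacks the lactone carbonyl and expels the ring A phenoxide (translactonisation, known for 4-hydroxycoumarins and 4-hydroxy-2-pyranones with salicylaldehydes) to give 11 and close ring D, and once 5 is consumed the free quinuclidine deprotonates the released prenyl-flanked phenol, which adds to C4 of the thiourea-bound 3-aroylcoumarin to close ring C, the chiral pocket setting C12a as S and the cis ring fusion fixing the labile C6a; the closest known reaction is the cinchona-thiourea-catalysed intramolecular oxa-Michael cyclisation of alkylidene β-keto esters to 3-carboxyflavanones.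

**Step 7**
Reactants: 12 (6aS,12aS)-8,10-bis(methoxymethoxy)-2-(2-methylbut-3-en-2-yl)-11-(3-methylbut-2-en-1-yl)-6a,12a-dihydro-6H,7H-chromeno[4,3-b]chromene-6,7-dione
Product: 14 (2S)-5,7-dihydroxy-2-[2-hydroxy-5-(2-methylbut-3-en-2-yl)phenyl]-8-(3-methylbut-2-en-1-yl)-2,3-dihydro-4H-chromen-4-one (CID51040684), via β-keto acid 13 (not isolated)
Conditions: 2 M aq HCl, THF, 50 °C
Reagents that add atoms: none
Why: Acid-catalysed hydrolysis of the activated aryl lactone gives β-keto acid 13, which decarboxylates spontaneously (β-keto acid decarboxylation) while both MOM acetals are hydrolysed in the same medium, and C2 is untouched because opening of ring C needs base, so the S configuration from step 6 is carried into 14.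

**Compound list**
1 | 2,4,6-trihydroxyacetophenone | CC(=O)c1c(O)cc(O)cc1O | starting material
2 | prenyl bromide (1-bromo-3-methylbut-2-ene) | CC(C)=CCBr | starting material
3 | 1-[2,4,6-trihydroxy-3-(3-methylbut-2-en-1-yl)phenyl]ethan-1-one | CC(=O)c1c(O)cc(O)c(CC=C(C)C)c1O | intermediate
4 | 1-[2-hydroxy-4,6-bis(methoxymethoxy)-3-(3-methylbut-2-en-1-yl)phenyl]ethan-1-one | CC(=O)c1c(OCOC)cc(OCOC)c(CC=C(C)C)c1O | intermediate
5 | 4-hydroxy-5,7-bis(methoxymethoxy)-8-(3-methylbut-2-en-1-yl)-2H-chromen-2-one | COCOc1cc(OCOC)c2c(O)cc(=O)oc2c1CC=C(C)C | intermediate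
6 | 4-bromophenol | Oc1ccc(Br)cc1 | starting material
7 | 4,4,5,5-tetramethyl-2-(3-methylbut-2-en-1-yl)-1,3,2-dioxaborolane | CC(C)=CCB1OC(C)(C)C(C)(C)O1 | starting material
8 | 4-(2-methylbut-3-en-2-yl)phenol | C=CC(C)(C)c1ccc(O)cc1 | intermediate
9 | 2-hydroxy-5-(2-methylbut-3-en-2-yl)benzaldehyde | C=CC(C)(C)c1ccc(O)c(C=O)c1 | intermediate
10 | 3-{[2-hydroxy-5-(2-methylbut-3-en-2-yl)phenyl]methylidene}-5,7-bis(methoxymethoxy)-8-(3-methylbut-2-en-1-yl)-2H-chromene-2,4(3H)-dione (E/Z mixture) | COCOc1cc(OCOC)c2C(=O)C(=Cc3cc(C(C)(C)C=C)ccc3O)C(=O)Oc2c1CC=C(C)C | intermediate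
11 | 3-[2-hydroxy-4,6-bis(methoxymethoxy)-3-(3-methylbut-2-en-1-yl)benzoyl]-6-(2-methylbut-3-en-2-yl)-2H-chromen-2-one | C=CC(C)(C)c1ccc2oc(=O)c(C(=O)c3c(OCOC)cc(OCOC)c(CC=C(C)C)c3O)cc2c1 | intermediate
12 | (6aS,12aS)-8,10-bis(methoxymethoxy)-2-(2-methylbut-3-en-2-yl)-11-(3-methylbut-2-en-1-yl)-6a,12a-dihydro-6H,7H-chromeno[4,3-b]chromene-6,7-dione (cis-fused keto form; C6a enolisable) | C=CC(C)(C)c1ccc2OC(=O)[C@@H]3C(=O)c4c(OCOC)cc(OCOC)c(CC=C(C)C)c4O[C@@H]3c2c1 | intermediate
13 | (2S)-2-[2-hydroxy-5-(2-methylbut-3-en-2-yl)phenyl]-5,7-bis(methoxymethoxy)-8-(3-methylbut-2-en-1-yl)-4-oxo-3,4-dihydro-2H-chromene-3-carboxylic acid (C3 not defined) | C=CC(C)(C)c1ccc(O)c([C@@H]2C(C(=O)O)C(=O)c3c(OCOC)cc(OCOC)c(CC=C(C)C)c3O2)c1 | intermediate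
14 | (2S)-5,7-dihydroxy-2-[2-hydroxy-5-(2-methylbut-3-en-2-yl)phenyl]-8-(3-methylbut-2-en-1-yl)-2,3-dihydro-4H-chromen-4-one | C=CC(C)(C)c1ccc(O)c([C@@H]2CC(=O)c3c(O)cc(O)c(CC=C(C)C)c3O2)c1 | target

**Step count**
Total steps: 7. Longest linear sequence: 5 steps (1 → 3 → 4 → 5 → 12 → 14).

**Steps most likely to fail, each with a fallback**

Step 6 (one-flask closure of rings D and C). The oxa-Michael addition onto the aroylcoumarin may stop at 11 for thermodynamic reasons or give low ee. The fallback sets out from 4 and 9 and comes back at 14; it gives up the lactone tether and uses an acyclic alkylidene β-keto ester. Compound 9 is capped (MOMCl, i-Pr2NEt, CH2Cl2) to 2-(methoxymethoxy)-5-(2-methylbut-3-en-2-yl)benzaldehyde F1, so that no lactone can form. Compound 4 is treated with Boc2O/DMAP and then LiN(SiMe3)2 in THF (carbonate oxygen-to-carbon acyl shift of Baker–Venkataraman type) to give the tert-butyl β-keto ester F2. Piperidinium acetate in refluxing toluene condenses F2 and F1 to the alkylidene β-keto ester F3. The cinchona thiourea (10 mol %, PhMe, −25 °C), used as the pseudo-enantiomer required for this substrate, closes ring C to the tert-butyl (2S)-flavanone-3-carboxylate F4. TsOH·H2O in toluene at 80 °C followed by 2 M HCl/THF removes the tert-butyl group, CO2 and the three MOM groups to give 14.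

Step 7 (lactone opening, decarboxylation and MOM removal in hot aqueous acid). The prenyl group next to the free 7-OH may cyclise or hydrate, or the lactone may hydrolyse too slowly. The fallback sets out from 12 and comes back at 14; it separates the events under neutral conditions. Heating 12 with allyl alcohol in toluene at 90 °C makes the β-keto aryl ester collapse to an acylketene with release of the ring B phenol, and allyl alcohol traps it as the allyl (2S)-flavanone-3-carboxylate F5. Pd(PPh3)4 with morpholine in THF at 23 °C (Tsuji deallylation–decarboxylation) gives the bis-MOM 2′-hydroxyflavanone F6. HCl in MeOH at 20 °C then removes the MOM groups to give 14.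

Step 4 (γ-selective coupling on a free bromophenol). The linear prenyl isomer or isoprene from β-hydride elimination may dominate. The fallback sets out from 6 and comes back at 8; it builds the quaternary carbon by enolate arylation and the vinyl group by olefination. Compound 6 is protected (MOMCl, i-Pr2NEt) as 1-bromo-4-(methoxymethoxy)benzene F7. α-Arylation of 2-methylpropanal ({Pd(allyl)Cl}2, 1,1′-bis(diphenylphosphino)ferrocene, Cs2CO3, dioxane, 80 °C) gives 2-[4-(methoxymethoxy)phenyl]-2-methylpropanal F8. Wittig methylenation (Ph3PCH3Br, KOtBu, THF) gives 1-(methoxymethoxy)-4-(2-methylbut-3-en-2-yl)benzene F9, and HCl in MeOH at 40 °C returns 8.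

**Further compounds**
F1 | step 6 | 2-(methoxymethoxy)-5-(2-methylbut-3-en-2-yl)benzaldehyde | C=CC(C)(C)c1ccc(OCOC)c(C=O)c1
F2 | step 6 | tert-butyl 3-[2-hydroxy-4,6-bis(methoxymethoxy)-3-(3-methylbut-2-en-1-yl)phenyl]-3-oxopropanoate | CC(C)(C)OC(=O)CC(=O)c1c(OCOC)cc(OCOC)c(CC=C(C)C)c1O
F3 | step 6 | tert-butyl 2-[2-hydroxy-4,6-bis(methoxymethoxy)-3-(3-methylbut-2-en-1-yl)benzoyl]-3-[2-(methoxymethoxy)-5-(2-methylbut-3-en-2-yl)phenyl]prop-2-enoate | CC(C)(C)OC(=O)C(=Cc1cc(C(C)(C)C=C)ccc1OCOC)C(=O)c1c(OCOC)cc(OCOC)c(CC=C(C)C)c1O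
F4 | step 6 | tert-butyl (2S)-5,7-bis(methoxymethoxy)-2-[2-(methoxymethoxy)-5-(2-methylbut-3-en-2-yl)phenyl]-8-(3-methylbut-2-en-1-yl)-4-oxo-3,4-dihydro-2H-chromene-3-carboxylate | C=CC(C)(C)c1ccc(OCOC)c([C@@H]2C(C(=O)OC(C)(C)C)C(=O)c3c(OCOC)cc(OCOC)c(CC=C(C)C)c3O2)c1
F5 | step 7 | prop-2-en-1-yl (2S)-2-[2-hydroxy-5-(2-methylbut-3-en-2-yl)phenyl]-5,7-bis(methoxymethoxy)-8-(3-methylbut-2-en-1-yl)-4-oxo-3,4-dihydro-2H-chromene-3-carboxylate | C=CC(C)(C)c1ccc(O)c([C@@H]2C(C(=O)OCC=C)C(=O)c3c(OCOC)cc(OCOC)c(CC=C(C)C)c3O2)c1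
F6 | step 7 | (2S)-2-[2-hydroxy-5-(2-methylbut-3-en-2-yl)phenyl]-5,7-bis(methoxymethoxy)-8-(3-methylbut-2-en-1-yl)-2,3-dihydro-4H-chromen-4-one | C=CC(C)(C)c1ccc(O)c([C@@H]2CC(=O)c3c(OCOC)cc(OCOC)c(CC=C(C)C)c3O2)c1
F7 | step 4 | 1-bromo-4-(methoxymethoxy)benzene | COCOc1ccc(Br)cc1
F8 | step 4 | 2-[4-(methoxymethoxy)phenyl]-2-methylpropanal | COCOc1ccc(C(C)(C)C=O)cc1
F9 | step 4 | 1-(methoxymethoxy)-4-(2-methylbut-3-en-2-yl)benzene | C=CC(C)(C)c1ccc(OCOC)cc1
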